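**Plan**

- Retrosynthesis: the enal is traced back to a 4-methoxybenzyl (PMB) protected allylic alcohol, the acetate and angelate C–O bonds are cut, the exocyclic C=CH2 is traced back to a ketone, and then the ring bond C2–C3 is cut.
- Enabling feature: in the dihydrofuran ring C3 is a benzylic carbinol carbon, and C2 carries O1 and a side-chain carbon that can stand as a ketone (the later acrolein alpha carbon). C2–C3 is therefore the bond of an intramolecular aldol between an aryloxymethyl ketone and an ortho aldehyde.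
- Forward, chain assembly: 4-hydroxyacetophenone gives the (R) side-chain carbinol (as its silyl ether) and is ortho-formylated. The phenol opens PMB glycidyl ether, and oxidation gives the keto aldehyde.
- Forward, ring and end game: the dihydrofuran ring, the only ring made, closes by a proline enamine aldol. Methylenation, acetylation, silyl-to-angelate exchange, PMB removal and oxidation finish the route.
- Stereochemistry: the side-chain centre comes from a Corey–Bakshi–Shibata reduction. C2 and C3 come together, cis, from the catalyst-controlled aldol, and no later step touches a stereocentre.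

Key step: step 9

Assumption: the sense of induction of L-proline is taken from the hydrogen-bonded enamine transition-state model of proline aldol reactions (attack on the enamine face syn to the carboxylic acid, as in the cyclohexanone series). If the cyclisation follows the opposite sense, D-proline is used in step 9 and nothing else changes.

Abbreviations: TBS = tert-butyldimethylsilyl, PMB = 4-methoxybenzyl.

**Route**

Step 1
Reactants: 1 4-hydroxyacetophenone
Product: 2 1-[4-(tert-butyldimethylsilyloxy)phenyl]ethan-1-one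
Conditions: TBSCl, imidazole, DMF, rt
Reagents that add atoms: tert-butyldimethylsilyl chloride, CC(C)(C)[Si](C)(C)Cl
Why: Standard silylation of the phenol masks the acidic OH so that the borane reduction in step 2 runs on a neutral aryl ketone.

Step 2
Reactants: 2 1-[4-(tert-butyldimethylsilyloxy)phenyl]ethan-1-one
Product: 3 (1R)-1-[4-(tert-butyldimethylsilyloxy)phenyl]ethan-1-ol
Conditions: (S)-2-methyl-CBS-oxazaborolidine (10 mol%), BH3·SMe2, THF, −20 °C; MeOH quench
Reagents that add atoms: none
Why: Corey–Bakshi–Shibata reduction, in which the (S)-oxazaborolidine–borane complex binds the ketone with the aryl group as the large substituent and delivers hydride to the Si face, should set the (R) carbinol centre of the side chain.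

Step 3
Reactants: 3 (1R)-1-[4-(tert-butyldimethylsilyloxy)phenyl]ethan-1-ol
Product: 4 tert-butyl{4-[(1R)-1-(tert-butyldimethylsilyloxy)ethyl]phenoxy}dimethylsilane
Conditions: TBSCl, imidazole, DMF, rt
Reagents that add atoms: tert-butyldimethylsilyl chloride, CC(C)(C)[Si](C)(C)Cl
Why: Silylation of the secondary alcohol installs an ether that should survive carbonate, the magnesium-mediated formylation, periodinane oxidation, proline and the zinc–titanium methylenation, yet falls to fluoride.

Step 4
Reactants: 4 tert-butyl{4-[(1R)-1-(tert-butyldimethylsilyloxy)ethyl]phenoxy}dimethylsilane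
Product: 5 4-[(1R)-1-(tert-butyldimethylsilyloxy)ethyl]phenol
Conditions: Cs2CO3 (0.5 equiv), DMF–H2O (10:1), rt
Reagents that add atoms: none
Why: Chemoselective desilylation should free only the phenol, because carbonate cleaves aryl silyl ethers (phenoxide leaving group) far faster than alkyl silyl ethers.

Step 5
Reactants: 5 4-[(1R)-1-(tert-butyldimethylsilyloxy)ethyl]phenol
Product: 7 5-[(1R)-1-(tert-butyldimethylsilyloxy)ethyl]-2-hydroxybenzaldehyde, via hydroxymethylphenol 6 (not isolated)
Conditions: MgCl2 (anhydrous), Et3N, paraformaldehyde, MeCN, reflux; aq. NH4Cl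
Reagents that add atoms: paraformaldehyde (as formaldehyde), C=O
Why: Casnati–Skattebøl ortho-formylation, in which the magnesium phenoxide delivers formaldehyde to the ortho carbon through a chelate and a second formaldehyde oxidises the hydroxymethyl group by hydride transfer, should give only the salicylaldehyde because the para position is blocked.

Step 6
Reactants: 8 4-methoxybenzyl alcohol; 9 epichlorohydrin (racemic)
Product: 10 2-[(4-methoxybenzyloxy)methyl]oxirane (racemic)
Conditions: 50% aq. NaOH, Bu4NHSO4 (cat.), excess 9, 0 °C → rt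
Reagents that add atoms: none
Why: Phase-transfer Williamson glycidylation is the standard route to glycidyl ethers, and the racemate suffices because the epoxide stereocentre later becomes the ketone carbon.

Step 7
Reactants: 7 5-[(1R)-1-(tert-butyldimethylsilyloxy)ethyl]-2-hydroxybenzaldehyde; 10 2-[(4-methoxybenzyloxy)methyl]oxirane
Product: 11 5-[(1R)-1-(tert-butyldimethylsilyloxy)ethyl]-2-[2-hydroxy-3-(4-methoxybenzyloxy)propoxy]benzaldehyde (mixture of the two carbinol epimers)
Conditions: K2CO3 (0.5 equiv), DMF, 80 °C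
Reagents that add atoms: none
Why: SN2 opening of the terminal epoxide at its CH2 carbon by the phenoxide (aryl glycidyl ether chemistry) forms the ArO–CH2 bond without any enolisable ketone being exposed to base; the new carbinol centre is not controlled and is erased in step 8.

Step 8
Reactants: 11 5-[(1R)-1-(tert-butyldimethylsilyloxy)ethyl]-2-[2-hydroxy-3-(4-methoxybenzyloxy)propoxy]benzaldehyde
Product: 12 5-[(1R)-1-(tert-butyldimethylsilyloxy)ethyl]-2-[3-(4-methoxybenzyloxy)-2-oxopropoxy]benzaldehyde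
Conditions: Dess–Martin periodinane, NaHCO3, CH2Cl2, 0 °C → rt
Reagents that add atoms: none
Why: Buffered Dess–Martin oxidation converts the secondary alcohol into the ketone without touching the aryl aldehyde, and its non-basic medium should prevent premature aldol condensation to a benzofuran.

Step 9
Reactants: 12 5-[(1R)-1-(tert-butyldimethylsilyloxy)ethyl]-2-[3-(4-methoxybenzyloxy)-2-oxopropoxy]benzaldehyde
Product: 14 1-{(2S,3R)-5-[(1R)-1-(tert-butyldimethylsilyloxy)ethyl]-3-hydroxy-2,3-dihydro-1-benzofuran-2-yl}-2-(4-methoxybenzyloxy)ethan-1-one (2,3-cis), via proline enamine 13 (not isolated)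
Conditions: L-proline (30 mol%), DMF (0.1 M), rt; pH 7 buffer work-up, product used promptly
Reagents that add atoms: none
Why: L-Proline condenses with the ketone of 12 to the E-enamine 13 on the aryloxy-bearing carbon, this carbon (the future C2) adds to the ortho aldehyde carbon (the future C3) while the carboxylic acid of the catalyst hydrogen-bonds to the aldehyde oxygen, and hydrolysis of the resulting iminium ion releases 14 and the catalyst. The closest known reaction type is the proline-catalysed intramolecular enamine aldol (Hajos–Parrish type), which has been applied to 2-(2-oxoalkoxy)benzaldehydes to give cis-2-acyl-2,3-dihydrobenzofuran-3-ols. The dihydrofuran ring closes in the 5-(enolexo)-exo-trig mode, with the enamine double bond outside the new ring and the aldehyde C=O exo to it. C2 is set by the catalyst, the aldehyde being delivered to the enamine face that carries the carboxylic acid of the (S)-pyrrolidine; C3 is set relative to C2 because the same hydrogen bond holds the aldehyde oxygen and the nitrogen-bearing enamine carbon on one side of the forming ring, which should give the cis (2S,3R) aldol. The step needs regioselection between the two alpha carbons of the ketone and freedom from dehydration: the substrate secures the first because only the aryloxy-side enamine reaches the aldehyde through a five-membered transition state (the benzyloxy-side enamine would have to close a seven-membered ring), and the neutral medium at room temperature secures the second.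

Step 10
Reactants: 14 1-{(2S,3R)-5-[(1R)-1-(tert-butyldimethylsilyloxy)ethyl]-3-hydroxy-2,3-dihydro-1-benzofuran-2-yl}-2-(4-methoxybenzyloxy)ethan-1-one
Product: 15 (2R,3R)-5-[(1R)-1-(tert-butyldimethylsilyloxy)ethyl]-2-[3-(4-methoxybenzyloxy)prop-1-en-2-yl]-2,3-dihydro-1-benzofuran-3-ol
Conditions: Zn, CH2Br2, TiCl4, THF (reagent pre-formed at 0–5 °C); then 14, CH2Cl2, 0 °C → rt; aq. NaHCO3
Reagents that add atoms: dibromomethane, BrCBr
Why: Takai–Lombardo methylenation uses a non-basic, oxophilic zinc–titanium methylene reagent that is known to methylenate enolisable alpha-alkoxy and hydroxyl-bearing ketones without epimerisation or retro-aldol cleavage, so the cis aldol should be carried into the 1,1-disubstituted alkene with C2 and C3 intact (the C2 descriptor changes from S to R only through the priority rules).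

Step 11
Reactants: 15 (2R,3R)-5-[(1R)-1-(tert-butyldimethylsilyloxy)ethyl]-2-[3-(4-methoxybenzyloxy)prop-1-en-2-yl]-2,3-dihydro-1-benzofuran-3-ol
Product: 16 (2R,3R)-5-[(1R)-1-(tert-butyldimethylsilyloxy)ethyl]-2-[3-(4-methoxybenzyloxy)prop-1-en-2-yl]-2,3-dihydro-1-benzofuran-3-yl acetate
Conditions: Ac2O, pyridine, DMAP (cat.), CH2Cl2, 0 °C → rt
Reagents that add atoms: acetic anhydride, CC(=O)OC(C)=O
Why: DMAP-catalysed acetylation of the benzylic alcohol is safe at this stage because, with the ketone gone, the C2 hydrogen is no longer acidic and elimination to a benzofuran is not available.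

Step 12
Reactants: 16 (2R,3R)-5-[(1R)-1-(tert-butyldimethylsilyloxy)ethyl]-2-[3-(4-methoxybenzyloxy)prop-1-en-2-yl]-2,3-dihydro-1-benzofuran-3-yl acetate
Product: 17 (2R,3R)-5-[(1R)-1-hydroxyethyl]-2-[3-(4-methoxybenzyloxy)prop-1-en-2-yl]-2,3-dihydro-1-benzofuran-3-yl acetate
Conditions: TBAF, AcOH (1:1), THF, 0 °C → rt
Reagents that add atoms: none
Why: Fluoride cleavage of the silyl ether, buffered with acetic acid so that the medium is not basic, should free the side-chain alcohol while the C3 acetate and the PMB ether stay in place.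

Step 13
Reactants: 17 (2R,3R)-5-[(1R)-1-hydroxyethyl]-2-[3-(4-methoxybenzyloxy)prop-1-en-2-yl]-2,3-dihydro-1-benzofuran-3-yl acetate; 18 angelic acid [(Z)-2-methylbut-2-enoic acid]
Product: 20 (1R)-1-{(2R,3R)-3-acetoxy-2-[3-(4-methoxybenzyloxy)prop-1-en-2-yl]-2,3-dihydro-1-benzofuran-5-yl}ethyl (Z)-2-methylbut-2-enoate, via angelic 2,4,6-trichlorobenzoic anhydride 19 (not isolated)
Conditions: 18, 2,4,6-trichlorobenzoyl chloride, Et3N, toluene, rt; then 17, 75 °C (no DMAP)
Reagents that add atoms: none
Why: Yamaguchi esterification without a nucleophilic catalyst lets the alcohol attack the less hindered angeloyl carbonyl of the mixed anhydride directly, which avoids the addition–elimination pathway that turns Z into E, and the carbinol centre is retained because only the O–acyl bond is formed.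

Step 14
Reactants: 20 (1R)-1-{(2R,3R)-3-acetoxy-2-[3-(4-methoxybenzyloxy)prop-1-en-2-yl]-2,3-dihydro-1-benzofuran-5-yl}ethyl (Z)-2-methylbut-2-enoate
Product: 21 (1R)-1-[(2R,3R)-3-acetoxy-2-(3-hydroxyprop-1-en-2-yl)-2,3-dihydro-1-benzofuran-5-yl]ethyl (Z)-2-methylbut-2-enoate
Conditions: DDQ, CH2Cl2–pH 7 phosphate buffer (10:1), 0 °C → rt
Reagents that add atoms: none
Why: Oxidative PMB cleavage (hydride abstraction by DDQ at the electron-rich benzylic position, then hydrolysis of the oxocarbenium ion) should spare both esters and the terminal alkene, and any over-oxidation of the allylic alcohol only anticipates step 15.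

Step 15
Reactants: 21 (1R)-1-[(2R,3R)-3-acetoxy-2-(3-hydroxyprop-1-en-2-yl)-2,3-dihydro-1-benzofuran-5-yl]ethyl (Z)-2-methylbut-2-enoate
Product: 22 (1R)-1-[(2R,3R)-3-acetoxy-2-(3-oxoprop-1-en-2-yl)-2,3-dihydro-1-benzofuran-5-yl]ethyl (Z)-2-methylbut-2-enoate (CNP0294391.3)
Conditions: Dess–Martin periodinane, NaHCO3, CH2Cl2, 0 °C
Reagents that add atoms: none
Why: Buffered Dess–Martin oxidation of the primary allylic alcohol to the 2-substituted acrolein runs without base, so neither ester should be cleaved and the aryloxy group at C2 should not be eliminated.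

**Compound list**

1 | 4-hydroxyacetophenone | CC(=O)c1ccc(O)cc1 | starting material
2 | 1-[4-(tert-butyldimethylsilyloxy)phenyl]ethan-1-one | CC(=O)c1ccc(O[Si](C)(C)C(C)(C)C)cc1 | intermediate
3 | (1R)-1-[4-(tert-butyldimethylsilyloxy)phenyl]ethan-1-ol | C[C@@H](O)c1ccc(O[Si](C)(C)C(C)(C)C)cc1 | intermediate
4 | tert-butyl{4-[(1R)-1-(tert-butyldimethylsilyloxy)ethyl]phenoxy}dimethylsilane | C[C@@H](O[Si](C)(C)C(C)(C)C)c1ccc(O[Si](C)(C)C(C)(C)C)cc1 | intermediate
5 | 4-[(1R)-1-(tert-butyldimethylsilyloxy)ethyl]phenol | C[C@@H](O[Si](C)(C)C(C)(C)C)c1ccc(O)cc1 | intermediate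
6 | 4-[(1R)-1-(tert-butyldimethylsilyloxy)ethyl]-2-(hydroxymethyl)phenol (present as its magnesium phenoxide, not isolated) | C[C@@H](O[Si](C)(C)C(C)(C)C)c1ccc(O)c(CO)c1 | intermediate
7 | 5-[(1R)-1-(tert-butyldimethylsilyloxy)ethyl]-2-hydroxybenzaldehyde | C[C@@H](O[Si](C)(C)C(C)(C)C)c1ccc(O)c(C=O)c1 | intermediate
8 | 4-methoxybenzyl alcohol | COc1ccc(CO)cc1 | starting material
9 | epichlorohydrin (racemic) | ClCC1CO1 | starting material
10 | 2-[(4-methoxybenzyloxy)methyl]oxirane (racemic) | COc1ccc(COCC2CO2)cc1 | intermediate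
11 | 5-[(1R)-1-(tert-butyldimethylsilyloxy)ethyl]-2-[2-hydroxy-3-(4-methoxybenzyloxy)propoxy]benzaldehyde (both carbinol epimers) | C[C@@H](O[Si](C)(C)C(C)(C)C)c1ccc(OCC(O)COCc2ccc(OC)cc2)c(C=O)c1 | intermediate
12 | 5-[(1R)-1-(tert-butyldimethylsilyloxy)ethyl]-2-[3-(4-methoxybenzyloxy)-2-oxopropoxy]benzaldehyde | C[C@@H](O[Si](C)(C)C(C)(C)C)c1ccc(OCC(=O)COCc2ccc(OC)cc2)c(C=O)c1 | intermediate
13 | (2S)-1-[(E)-1-{4-[(1R)-1-(tert-butyldimethylsilyloxy)ethyl]-2-formylphenoxy}-3-(4-methoxybenzyloxy)prop-1-en-2-yl]pyrrolidine-2-carboxylic acid (proline enamine, not isolated) | OC(=O)[C@@H]1CCCN1/C(COCc2ccc(OC)cc2)=C/Oc3ccc(cc3C=O)[C@@H](C)O[Si](C)(C)C(C)(C)C | intermediate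
14 | 1-{(2S,3R)-5-[(1R)-1-(tert-butyldimethylsilyloxy)ethyl]-3-hydroxy-2,3-dihydro-1-benzofuran-2-yl}-2-(4-methoxybenzyloxy)ethan-1-one (2,3-cis) | COc1ccc(COCC(=O)[C@H]2Oc3ccc([C@@H](C)O[Si](C)(C)C(C)(C)C)cc3[C@H]2O)cc1 | intermediate
15 | (2R,3R)-5-[(1R)-1-(tert-butyldimethylsilyloxy)ethyl]-2-[3-(4-methoxybenzyloxy)prop-1-en-2-yl]-2,3-dihydro-1-benzofuran-3-ol (2,3-cis) | C=C(COCc1ccc(OC)cc1)[C@H]2Oc3ccc([C@@H](C)O[Si](C)(C)C(C)(C)C)cc3[C@H]2O | intermediate
16 | (2R,3R)-5-[(1R)-1-(tert-butyldimethylsilyloxy)ethyl]-2-[3-(4-methoxybenzyloxy)prop-1-en-2-yl]-2,3-dihydro-1-benzofuran-3-yl acetate | C=C(COCc1ccc(OC)cc1)[C@H]2Oc3ccc([C@@H](C)O[Si](C)(C)C(C)(C)C)cc3[C@H]2OC(C)=O | intermediate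
17 | (2R,3R)-5-[(1R)-1-hydroxyethyl]-2-[3-(4-methoxybenzyloxy)prop-1-en-2-yl]-2,3-dihydro-1-benzofuran-3-yl acetate | C=C(COCc1ccc(OC)cc1)[C@H]2Oc3ccc([C@@H](C)O)cc3[C@H]2OC(C)=O | intermediate
18 | angelic acid, (Z)-2-methylbut-2-enoic acid | C/C=C(C)\C(=O)O | starting material
19 | angelic 2,4,6-trichlorobenzoic anhydride (not isolated) | C/C=C(C)\C(=O)OC(=O)c1c(Cl)cc(Cl)cc1Cl | intermediate
20 | (1R)-1-{(2R,3R)-3-acetoxy-2-[3-(4-methoxybenzyloxy)prop-1-en-2-yl]-2,3-dihydro-1-benzofuran-5-yl}ethyl (Z)-2-methylbut-2-enoate | C=C(COCc1ccc(OC)cc1)[C@H]2Oc3ccc([C@@H](C)OC(=O)/C(C)=C\C)cc3[C@H]2OC(C)=O | intermediate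
21 | (1R)-1-[(2R,3R)-3-acetoxy-2-(3-hydroxyprop-1-en-2-yl)-2,3-dihydro-1-benzofuran-5-yl]ethyl (Z)-2-methylbut-2-enoate | C=C(CO)[C@H]1Oc2ccc([C@@H](C)OC(=O)/C(C)=C\C)cc2[C@H]1OC(C)=O | intermediate
22 | (1R)-1-[(2R,3R)-3-acetoxy-2-(3-oxoprop-1-en-2-yl)-2,3-dihydro-1-benzofuran-5-yl]ethyl (Z)-2-methylbut-2-enoate | C=C(C=O)[C@H]1Oc2ccc([C@@H](C)OC(=O)/C(C)=C\C)cc2[C@H]1OC(C)=O | target

**Step count**

Total steps: 15. Longest linear sequence: 14 steps (1 to 22 through steps 1–5 and 7–15); step 6 is the only side-branch step.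

**Steps most likely to fail**

Step 9 (key aldol). The extra ether oxygen on the ketone may let enamine formation compete at the benzyloxy-bearing carbon or blur the facial discrimination. The slowly forming aldol may also lose water to the aromatic 2-acylbenzofuran. The fallback sets out from 7 and comes back at 21; it moves the aldol to the parent methyl ketone and brings in the acrolein oxygen last by allylic C–H oxidation.
- Compound 7 would be alkylated with chloroacetone (K2CO3, KI cat., DMF, 0 °C, stopped as soon as 7 is consumed) to 5-[(1R)-1-(tert-butyldimethylsilyloxy)ethyl]-2-(2-oxopropoxy)benzaldehyde F1.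
- L-Proline in DMF should then give 1-{(2S,3R)-5-[(1R)-1-(tert-butyldimethylsilyloxy)ethyl]-3-hydroxy-2,3-dihydro-1-benzofuran-2-yl}ethan-1-one F2.
- Methylenation as in step 10 should give (2R,3R)-5-[(1R)-1-(tert-butyldimethylsilyloxy)ethyl]-2-(prop-1-en-2-yl)-2,3-dihydro-1-benzofuran-3-ol F3.
- Acetylation as in step 11 gives (2R,3R)-5-[(1R)-1-(tert-butyldimethylsilyloxy)ethyl]-2-(prop-1-en-2-yl)-2,3-dihydro-1-benzofuran-3-yl acetate F4.
- Buffered TBAF as in step 12 gives (2R,3R)-5-[(1R)-1-hydroxyethyl]-2-(prop-1-en-2-yl)-2,3-dihydro-1-benzofuran-3-yl acetate F5.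
- Angeloylation as in step 13 gives (1R)-1-[(2R,3R)-3-acetoxy-2-(prop-1-en-2-yl)-2,3-dihydro-1-benzofuran-5-yl]ethyl (Z)-2-methylbut-2-enoate F6.
- Allylic oxidation of the isopropenyl methyl group of F6 with SeO2 (cat.) and tert-butyl hydroperoxide in CH2Cl2 (ene reaction followed by a [2,3]-sigmatropic shift) should give 21, which step 15 completes. The C2 methine is deactivated by its oxygen, and the angelate methyls sit on an electron-poor alkene.

Step 10 (methylenation). The zinc and titanium Lewis acids may trigger retro-aldol cleavage or loss of the free beta-hydroxyl towards the benzofuran, or the metal alkoxide of that hydroxyl may stall the methylene transfer. The fallback sets out from 14 and comes back at 15; it caps the hydroxyl and uses a titanocene methylidene.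
- Silylation of 14 (Et3SiOTf, 2,6-lutidine, CH2Cl2, −78 °C) gives 1-{(2S,3R)-5-[(1R)-1-(tert-butyldimethylsilyloxy)ethyl]-3-(triethylsilyloxy)-2,3-dihydro-1-benzofuran-2-yl}-2-(4-methoxybenzyloxy)ethan-1-one F7.
- Petasis methylenation (Cp2TiMe2, toluene, 65 °C) should give tert-butyl{(1R)-1-[(2R,3R)-2-[3-(4-methoxybenzyloxy)prop-1-en-2-yl]-3-(triethylsilyloxy)-2,3-dihydro-1-benzofuran-5-yl]ethoxy}dimethylsilane F8.
- Selective removal of the triethylsilyl group (HF·pyridine, pyridine, THF, 0 °C) returns 15.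

Step 13 (angeloylation). The activated acyl unit may isomerise from Z to E (tiglate), or the para-alkoxybenzylic alcohol may ionise or eliminate at the temperature that DMAP-free acylation needs. The fallback sets out from 17 and comes back at 20; it builds the Z double bond on the ester instead of transferring it.
- Compound 17 is esterified at room temperature with 2-[bis(2,2,2-trifluoroethoxy)phosphoryl]propanoic acid (EDC·HCl, DMAP cat., CH2Cl2) to (1R)-1-{(2R,3R)-3-acetoxy-2-[3-(4-methoxybenzyloxy)prop-1-en-2-yl]-2,3-dihydro-1-benzofuran-5-yl}ethyl 2-[bis(2,2,2-trifluoroethoxy)phosphoryl]propanoate F9 (both epimers at the phosphonate carbon).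
- Still–Gennari olefination of F9 with acetaldehyde (KHMDS, 18-crown-6, THF, −78 °C) should give the Z-trisubstituted enoate 20.

**Further compounds**

F1 | step 9 | 5-[(1R)-1-(tert-butyldimethylsilyloxy)ethyl]-2-(2-oxopropoxy)benzaldehyde | C[C@@H](O[Si](C)(C)C(C)(C)C)c1ccc(OCC(C)=O)c(C=O)c1
F2 | step 9 | 1-{(2S,3R)-5-[(1R)-1-(tert-butyldimethylsilyloxy)ethyl]-3-hydroxy-2,3-dihydro-1-benzofuran-2-yl}ethan-1-one | CC(=O)[C@H]1Oc2ccc([C@@H](C)O[Si](C)(C)C(C)(C)C)cc2[C@H]1O
F3 | step 9 | (2R,3R)-5-[(1R)-1-(tert-butyldimethylsilyloxy)ethyl]-2-(prop-1-en-2-yl)-2,3-dihydro-1-benzofuran-3-ol | C=C(C)[C@H]1Oc2ccc([C@@H](C)O[Si](C)(C)C(C)(C)C)cc2[C@H]1O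
F4 | step 9 | (2R,3R)-5-[(1R)-1-(tert-butyldimethylsilyloxy)ethyl]-2-(prop-1-en-2-yl)-2,3-dihydro-1-benzofuran-3-yl acetate | C=C(C)[C@H]1Oc2ccc([C@@H](C)O[Si](C)(C)C(C)(C)C)cc2[C@H]1OC(C)=O
F5 | step 9 | (2R,3R)-5-[(1R)-1-hydroxyethyl]-2-(prop-1-en-2-yl)-2,3-dihydro-1-benzofuran-3-yl acetate | C=C(C)[C@H]1Oc2ccc([C@@H](C)O)cc2[C@H]1OC(C)=O
F6 | step 9 | (1R)-1-[(2R,3R)-3-acetoxy-2-(prop-1-en-2-yl)-2,3-dihydro-1-benzofuran-5-yl]ethyl (Z)-2-methylbut-2-enoate | C=C(C)[C@H]1Oc2ccc([C@@H](C)OC(=O)/C(C)=C\C)cc2[C@H]1OC(C)=O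
F7 | step 10 | 1-{(2S,3R)-5-[(1R)-1-(tert-butyldimethylsilyloxy)ethyl]-3-(triethylsilyloxy)-2,3-dihydro-1-benzofuran-2-yl}-2-(4-methoxybenzyloxy)ethan-1-one | COc1ccc(COCC(=O)[C@H]2Oc3ccc([C@@H](C)O[Si](C)(C)C(C)(C)C)cc3[C@H]2O[Si](CC)(CC)CC)cc1
F8 | step 10 | tert-butyl{(1R)-1-[(2R,3R)-2-[3-(4-methoxybenzyloxy)prop-1-en-2-yl]-3-(triethylsilyloxy)-2,3-dihydro-1-benzofuran-5-yl]ethoxy}dimethylsilane | C=C(COCc1ccc(OC)cc1)[C@H]2Oc3ccc([C@@H](C)O[Si](C)(C)C(C)(C)C)cc3[C@H]2O[Si](CC)(CC)CC
F9 | step 13 | (1R)-1-{(2R,3R)-3-acetoxy-2-[3-(4-methoxybenzyloxy)prop-1-en-2-yl]-2,3-dihydro-1-benzofuran-5-yl}ethyl 2-[bis(2,2,2-trifluoroethoxy)phosphoryl]propanoate | C=C(COCc1ccc(OC)cc1)[C@H]2Oc3ccc([C@@H](C)OC(=O)C(C)P(=O)(OCC(F)(F)F)OCC(F)(F)F)cc3[C@H]2OC(C)=O
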